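The 14-membered ring (C1 carries CO2Me, C2 is the enoate CH, C4 the stereocentre, numbering running on to C14; side chain C15–C19 on C4) is cut at C5–C6. C6 is the allylic CH2 on the C7=C8 trisubstituted alkene and C5 is the CH2 beside C4, so a nitro group on C5, which arrives with C5 when C4 is set by asymmetric nitromethane addition, turns C5 into a soft nucleophile. One palladium-catalysed allylic alkylation then forms C5–C6 and closes the ring, and the nitro group is removed afterwards. The precursor is an open-chain primary nitro compound that holds the E-enoate and an (E)-allylic methyl carbonate at C6.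

Key step: step 12

Remarks on the chemistry
- Geranyl carbon 1 becomes ring carbon C13, so C14 has to be added by a one-carbon homologation (steps 5 and 6) before the ylide carbon C1 is attached.
- The carbonate is put on before the Wittig step, so the Wittig product is the cyclisation substrate itself and no protecting group is needed.
- Assumption: the (R)-catalyst in step 4 is taken to give (R)-C4 by analogy with cinnamaldehyde, where the (S)-catalyst gives the (S)-adduct with the same priority order of substituents.
- C5 of compound 19 forms as a mixture of epimers; both are carried on because step 13 removes this centre.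
- (i-PrO)Me2SiCH2MgCl is made beforehand from commercial (chloromethyl)dimethyl(propan-2-yloxy)silane and Mg in THF.

Step 1
Reactants: 1 propargyl alcohol; 2 prenyl bromide
Product: 4 (2E)-2,6-dimethylhepta-2,5-dien-1-ol, via alkenylalane 3 (not isolated)
Conditions: AlMe3 (3 equiv), (C5H5)2ZrCl2 (0.25 equiv), CH2Cl2, 0 °C to rt; then 2, Pd(PPh3)4 (5 mol%), THF, rt; aqueous work-up
Reagents that add atoms: trimethylaluminium, C[Al](C)C
Why: Negishi zirconium-catalysed carboalumination adds Me and Al syn across the alkyne of the aluminium alkoxide of 1 with Al on the terminal carbon, which fixes the E geometry of C15=C16, and the alkenylalane 3 then couples under zerovalent palladium catalysis at the primary terminus of the prenyl π-allyl unit with retention of both alkene geometries.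

Step 2
Reactants: 4 (2E)-2,6-dimethylhepta-2,5-dien-1-ol
Product: 5 (2E)-2,6-dimethylhepta-2,5-dienal
Conditions: MnO2 (activated, excess), CH2Cl2, rt
Reagents that add atoms: none
Why: MnO2 oxidation of a primary allylic alcohol stops at the enal under neutral conditions, so the E geometry and the skipped diene are kept.

Step 3
Reactants: 5 (2E)-2,6-dimethylhepta-2,5-dienal
Product: 6 (2E,4E)-4,8-dimethylnona-2,4,7-trienal
Conditions: Ph3P=CHCHO (1.2 equiv), toluene, 80 °C
Reagents that add atoms: (triphenylphosphoranylidene)acetaldehyde, O=CC=P(c1ccccc1)(c1ccccc1)c1ccccc1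
Why: Wittig reaction with the formyl-stabilised ylide adds C2 and C3 and gives the E-disubstituted alkene expected for a stabilised ylide, while a small excess of reagent limits a second homologation of the more conjugated, less electrophilic product.

Step 4
Reactants: 6 (2E,4E)-4,8-dimethylnona-2,4,7-trienal; 7 nitromethane
Product: 8 (3R,4E)-4,8-dimethyl-3-(nitromethyl)nona-4,7-dienal
Conditions: (R)-2-[diphenyl(trimethylsilyloxy)methyl]pyrrolidine (10 mol%), PhCO2H (20 mol%), nitromethane in threefold excess, MeOH, rt
Reagents that add atoms: none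
Why: Iminium-ion catalysis (asymmetric nitro-Michael addition with a diarylprolinol silyl ether): the bulky CPh2OSiMe3 group shields one face of the E-iminium ion of 6, the nitronate attacks C4, the unsubstituted position next to the iminium carbon, from the open face, and with the (R)-catalyst this sets C4 as R.

Step 5
Reactants: 9 geranyl bromide
Product: 10 [(3E)-4,8-dimethylnona-3,7-dien-1-yl](dimethyl)(propan-2-yloxy)silane
Conditions: (i-PrO)Me2SiCH2MgCl (1.5 equiv), CuI (10 mol%), THF, 0 °C to rt
Reagents that add atoms: [dimethyl(propan-2-yloxy)silyl]methylmagnesium chloride, CC(C)O[Si](C)(C)C[Mg]Cl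
Why: Copper-catalysed Grignard coupling displaces the primary allylic bromide at the α-carbon with retention of the E-alkene and so adds C14 as a masked hydroxymethyl group (Kumada–Tamao reagent).

Step 6
Reactants: 10 [(3E)-4,8-dimethylnona-3,7-dien-1-yl](dimethyl)(propan-2-yloxy)silane
Product: 11 (3E)-4,8-dimethylnona-3,7-dien-1-ol
Conditions: 30% H2O2, KF, KHCO3, THF/MeOH, rt
Reagents that add atoms: hydrogen peroxide, OO
Why: Tamao oxidation: fluoride-activated silicon takes up hydroperoxide, the primary alkyl group migrates from Si to O and hydrolysis frees the alcohol, while isolated trisubstituted alkenes do not react with basic H2O2.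

Step 7
Reactants: 11 (3E)-4,8-dimethylnona-3,7-dien-1-ol
Product: 12 (6E)-9-bromo-2,6-dimethylnona-2,6-diene
Conditions: CBr4, PPh3, CH2Cl2, 0 °C
Reagents that add atoms: tetrabromomethane, BrC(Br)(Br)Br
Why: Appel reaction: the oxyphosphonium ion of the primary homoallylic alcohol is displaced by bromide in an SN2 step under neutral conditions that leave both alkenes in place.

Step 8
Reactants: 12 (6E)-9-bromo-2,6-dimethylnona-2,6-diene
Product: 13 (2E,6E)-9-bromo-2,6-dimethylnona-2,6-dien-1-ol
Conditions: SeO2 (0.5 equiv), t-BuOOH (3 equiv), salicylic acid (10 mol%), CH2Cl2, 0 °C to rt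
Reagents that add atoms: tert-butyl hydroperoxide, CC(C)(C)OO
Why: Allylic oxidation with catalytic SeO2 and t-BuOOH (ene reaction followed by 2,3-sigmatropic shift) attacks the terminal isopropylidene group at its E-methyl, which gives the (E)-2-methylallylic alcohol with C6 oxygenated, and a primary alkyl bromide tolerates these conditions.

Step 9
Reactants: 13 (2E,6E)-9-bromo-2,6-dimethylnona-2,6-dien-1-ol
Product: 14 (2E,6E)-9-bromo-2,6-dimethylnona-2,6-dien-1-yl methyl carbonate
Conditions: ClCO2Me (1.5 equiv), pyridine, CH2Cl2, 0 °C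
Reagents that add atoms: methyl chloroformate, COC(Cl)=O
Why: O-Acylation of the primary allylic alcohol with methyl chloroformate and pyridine gives the methyl carbonate that will serve as leaving group and internal base source in step 12, without touching the alkyl bromide.

Step 10
Reactants: 14 (2E,6E)-9-bromo-2,6-dimethylnona-2,6-dien-1-yl methyl carbonate
Product: 17 methyl (5E,9E)-11-(methoxycarbonyloxy)-6,10-dimethyl-2-(triphenyl-λ5-phosphanylidene)undeca-5,9-dienoate, via iodo carbonate 15 (not isolated), via phosphonium iodide 16 (not isolated)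
Conditions: Ph3P=CHCO2Me (1.9 equiv), NaI (1.2 equiv), MeCN, 80 °C; filtration from the phosphonium salt
Reagents that add atoms: methyl (triphenylphosphoranylidene)acetate, COC(=O)C=P(c1ccccc1)(c1ccccc1)c1ccccc1
Why: Finkelstein exchange to the iodide 15 is followed by C-alkylation of the ester-stabilised ylide (Bestmann alkylation) and by proton transfer from the salt 16 to a second equivalent of ylide (transylidation), which gives the α-substituted stabilised ylide and attaches C1 to C14, the uncatalysed allylic carbonate being inert to these soft nucleophiles.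

Step 11
Reactants: 8 (3R,4E)-4,8-dimethyl-3-(nitromethyl)nona-4,7-dienal; 17 methyl (5E,9E)-11-(methoxycarbonyloxy)-6,10-dimethyl-2-(triphenyl-λ5-phosphanylidene)undeca-5,9-dienoate
Product: 18 methyl (2E,5E,9E)-2-[(3R,4E)-4,8-dimethyl-3-(nitromethyl)nona-4,7-dien-1-ylidene]-11-(methoxycarbonyloxy)-6,10-dimethylundeca-5,9-dienoate
Conditions: toluene, 60 °C
Reagents that add atoms: none
Why: Wittig reaction of an α-substituted ester-stabilised ylide with an unhindered aliphatic aldehyde gives the trisubstituted enoate with the ester trans to C3 (E), and the neutral ylide is too weakly basic to deprotonate the nitro group or to disturb C4.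

Step 12
Reactants: 18 methyl (2E,5E,9E)-2-[(3R,4E)-4,8-dimethyl-3-(nitromethyl)nona-4,7-dien-1-ylidene]-11-(methoxycarbonyloxy)-6,10-dimethylundeca-5,9-dienoate
Product: 19 methyl (1E,4E,8E,11RS,12R)-5,9-dimethyl-12-[(2E)-6-methylhepta-2,5-dien-2-yl]-11-nitrocyclotetradeca-1(14),4,8-triene-1-carboxylate
Conditions: Pd(PPh3)4 (10 mol%), THF, 65 °C, 18 added by syringe pump over 10 h (final 0.002 M)
Reagents that add atoms: none
Why: Zerovalent palladium ionises the allylic carbonate at C6 with loss of CO2 to a syn π-allyl complex over C6–C7–C8, and the methoxide set free deprotonates C5, the most acidic position (Tsuji–Trost allylic alkylation under neutral conditions). The closest known reactions are the palladium-catalysed macrocyclisations of stabilised carbanions onto allylic esters and the allylation of nitroalkanes with allylic carbonates. The nitronate carbon C5 attacks the C6 terminus anti to palladium, which closes the 14-membered ring in the endo sense of the allyl unit so that C7=C8 stays in the ring, whereas attack at C8 would give a 12-membered ring with an exocyclic isopropenyl group. C5 becomes a stereocentre without control, which does not matter because the nitro group is removed in step 13, while C4 is not acidic and keeps its configuration. The step needs attack at C6 over C8 (secured by the unhindered primary terminus and the lower strain of the larger ring), E geometry at C7=C8 (the syn complex from the (E)-carbonate is kept), C- over O-allylation (O-allylation of a nitronate is reversible under palladium catalysis) and ring closure over oligomerisation (slow addition at high dilution).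

Step 13
Reactants: 19 methyl (1E,4E,8E,11RS,12R)-5,9-dimethyl-12-[(2E)-6-methylhepta-2,5-dien-2-yl]-11-nitrocyclotetradeca-1(14),4,8-triene-1-carboxylate
Product: 20 methyl (1E,4E,8E,12R)-5,9-dimethyl-12-[(2E)-6-methylhepta-2,5-dien-2-yl]cyclotetradeca-1(14),4,8-triene-1-carboxylate
Conditions: Bu3SnH (5 equiv), AIBN (0.3 equiv, in portions), toluene, 110 °C
Reagents that add atoms: none
Why: Radical denitration of a secondary nitroalkane with Bu3SnH in refluxing toluene: the tin radical adds to an oxygen of the nitro group, the adduct fragments at the C5–N bond and the C5 radical takes hydrogen from the excess Bu3SnH before it can rearrange, so both C5 epimers give the same product and C4 is untouched.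

Compound list
1 | propargyl alcohol | C#CCO | starting material
2 | prenyl bromide (1-bromo-3-methylbut-2-ene) | CC(C)=CCBr | starting material
3 | dimethyl[(1E)-3-(dimethylalumanyloxy)-2-methylprop-1-en-1-yl]alumane (not isolated) | C[Al](C)/C=C(\C)CO[Al](C)C | intermediate
4 | (2E)-2,6-dimethylhepta-2,5-dien-1-ol | OC/C(C)=C/CC=C(C)C | intermediate
5 | (2E)-2,6-dimethylhepta-2,5-dienal | O=C/C(C)=C/CC=C(C)C | intermediate
6 | (2E,4E)-4,8-dimethylnona-2,4,7-trienal | O=C/C=C/C(C)=C/CC=C(C)C | intermediate
7 | nitromethane | C[N+](=O)[O-] | starting material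
8 | (3R,4E)-4,8-dimethyl-3-(nitromethyl)nona-4,7-dienal | [O-][N+](=O)C[C@@H](/C(C)=C/CC=C(C)C)CC=O | intermediate
9 | geranyl bromide | CC(C)=CCC/C(C)=C/CBr | starting material
10 | [(3E)-4,8-dimethylnona-3,7-dien-1-yl](dimethyl)(propan-2-yloxy)silane | CC(C)=CCC/C(C)=C/CC[Si](C)(C)OC(C)C | intermediate
11 | (3E)-4,8-dimethylnona-3,7-dien-1-ol (homogeraniol) | CC(C)=CCC/C(C)=C/CCO | intermediate
12 | (6E)-9-bromo-2,6-dimethylnona-2,6-diene | CC(C)=CCC/C(C)=C/CCBr | intermediate
13 | (2E,6E)-9-bromo-2,6-dimethylnona-2,6-dien-1-ol | OC/C(C)=C/CC/C(C)=C/CCBr | intermediate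
14 | (2E,6E)-9-bromo-2,6-dimethylnona-2,6-dien-1-yl methyl carbonate | COC(=O)OC/C(C)=C/CC/C(C)=C/CCBr | intermediate
15 | (2E,6E)-9-iodo-2,6-dimethylnona-2,6-dien-1-yl methyl carbonate (not isolated) | COC(=O)OC/C(C)=C/CC/C(C)=C/CCI | intermediate
16 | [(5E,9E)-1-methoxy-11-(methoxycarbonyloxy)-6,10-dimethyl-1-oxoundeca-5,9-dien-2-yl]triphenylphosphonium iodide (not isolated) | [I-].COC(=O)C(CC/C=C(C)/CC/C=C(C)/COC(=O)OC)[P+](c1ccccc1)(c1ccccc1)c1ccccc1 | intermediate
17 | methyl (5E,9E)-11-(methoxycarbonyloxy)-6,10-dimethyl-2-(triphenyl-λ5-phosphanylidene)undeca-5,9-dienoate | COC(=O)C(CC/C=C(C)/CC/C=C(C)/COC(=O)OC)=P(c1ccccc1)(c1ccccc1)c1ccccc1 | intermediate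
18 | methyl (2E,5E,9E)-2-[(3R,4E)-4,8-dimethyl-3-(nitromethyl)nona-4,7-dien-1-ylidene]-11-(methoxycarbonyloxy)-6,10-dimethylundeca-5,9-dienoate (nitro on C5, carbonate on C6) | [O-][N+](=O)C[C@@H](/C(C)=C/CC=C(C)C)C/C=C(\CC/C=C(C)/CC/C=C(C)/COC(=O)OC)C(=O)OC | intermediate
19 | methyl (1E,4E,8E,11RS,12R)-5,9-dimethyl-12-[(2E)-6-methylhepta-2,5-dien-2-yl]-11-nitrocyclotetradeca-1(14),4,8-triene-1-carboxylate (nitro on C5, both epimers) | COC(=O)/C1=C/C[C@H](/C(C)=C/CC=C(C)C)C([N+](=O)[O-])C/C(C)=C/CC/C(C)=C/CC1 | intermediate
20 | methyl (1E,4E,8E,12R)-5,9-dimethyl-12-[(2E)-6-methylhepta-2,5-dien-2-yl]cyclotetradeca-1(14),4,8-triene-1-carboxylate | COC(=O)/C1=C/C[C@H](/C(C)=C/CC=C(C)C)CC/C(C)=C/CC/C(C)=C/CC1 | target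

Total step count: 13. Longest linear sequence: 9 steps (steps 5 to 13, from geranyl bromide 9); the other branch is steps 1 to 4.

Steps most likely to fail

Step 12. The ring closure may lose to intermolecular allylation (oligomers), to O-allylation followed by breakdown of the nitronic ester, to attack at C8, or to syn–anti exchange of the π-allyl complex that erodes the E geometry. The fallback makes C5–C6 between two small molecules and closes the ring at C1=C2 instead. It sets out from 8 and 14. Aldehyde 8 is protected with HC(OMe)3 and PPTS in MeOH as (3R,4E)-1,1-dimethoxy-4,8-dimethyl-3-(nitromethyl)nona-4,7-diene F1. An excess of F1 is allylated at the nitro carbon with 14 under Pd(PPh3)4 in THF at 50 °C, a known intermolecular allylation of a nitroalkane with an allylic carbonate, to give the acetal bromide F2. Treatment as in step 10 leads through the acetal iodide F3 and the acetal phosphonium iodide F4 to the acetal ylide F5. Aqueous HCl in THF protonates the ylide and hydrolyses the acetal to the phosphonium chloride aldehyde F6. Slow addition of F6 to Et3N in CH2Cl2 at high dilution starts an intramolecular Wittig reaction, which comes back to the route at 19.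

Step 13. The tin adduct may cleave at N–O instead of C–N and stop at the oxime, the reversible addition of tin radicals may isomerise an alkene, or the homoallylic C5 radical may rearrange by vinyl migration. The fallback sets out from 19. Zn dust in AcOH at rt reduces the nitro group to the primary amine F7. Direct deamination of F7 with N-(benzyloxy)-N-(pivaloyloxy)-4-(trifluoromethyl)benzamide in MeCN at 45 °C, which proceeds through a monoalkyl diazene that loses N2, comes back to the route at 20.

Step 4. The iminium ion may be deprotonated at C17 to a polyenamine, which lets the C18=C19 alkene drift into conjugation; the nitronate may attack C16 instead of C4; or facial control may be poor with the branched dienyl group. The fallback switches to enamine activation, so that the polyene is never bound to the catalyst. It sets out from 5, which makes step 3 and compound 6 unnecessary. Aldehyde 5 is condensed with nitromethane (NH4OAc, AcOH, 80 °C), passing through the nitro alcohol F8, which is not isolated, to the nitrodiene F9. Acetaldehyde (10 equiv) is then added to F9 with (R)-2-[diphenyl(trimethylsilyloxy)methyl]pyrrolidine in 1,4-dioxane at rt, a known enamine Michael addition to nitroalkenes, which comes back to the route at 8.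

Further compounds
F1 | step 12 | (3R,4E)-1,1-dimethoxy-4,8-dimethyl-3-(nitromethyl)nona-4,7-diene | [O-][N+](=O)C[C@@H](/C(C)=C/CC=C(C)C)CC(OC)OC
F2 | step 12 | (3R,6E,10E)-13-bromo-1,1-dimethoxy-6,10-dimethyl-3-[(2E)-6-methylhepta-2,5-dien-2-yl]-4-nitrotrideca-6,10-diene (both C4 epimers) | [O-][N+](=O)C(C/C(C)=C/CC/C(C)=C/CCBr)[C@@H](/C(C)=C/CC=C(C)C)CC(OC)OC
F3 | step 12 | (3R,6E,10E)-13-iodo-1,1-dimethoxy-6,10-dimethyl-3-[(2E)-6-methylhepta-2,5-dien-2-yl]-4-nitrotrideca-6,10-diene | [O-][N+](=O)C(C/C(C)=C/CC/C(C)=C/CCI)[C@@H](/C(C)=C/CC=C(C)C)CC(OC)OC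
F4 | step 12 | [(5E,9E,13R)-1,15,15-trimethoxy-6,10-dimethyl-13-[(2E)-6-methylhepta-2,5-dien-2-yl]-12-nitro-1-oxopentadeca-5,9-dien-2-yl]triphenylphosphonium iodide | [I-].[O-][N+](=O)C(C/C(C)=C/CC/C(C)=C/CCC(C(=O)OC)[P+](c1ccccc1)(c1ccccc1)c1ccccc1)[C@@H](/C(C)=C/CC=C(C)C)CC(OC)OC
F5 | step 12 | methyl (5E,9E,13R)-15,15-dimethoxy-6,10-dimethyl-13-[(2E)-6-methylhepta-2,5-dien-2-yl]-12-nitro-2-(triphenyl-λ5-phosphanylidene)pentadeca-5,9-dienoate | [O-][N+](=O)C(C/C(C)=C/CC/C(C)=C/CCC(C(=O)OC)=P(c1ccccc1)(c1ccccc1)c1ccccc1)[C@@H](/C(C)=C/CC=C(C)C)CC(OC)OC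
F6 | step 12 | [(5E,9E,13R)-1-methoxy-6,10-dimethyl-13-[(2E)-6-methylhepta-2,5-dien-2-yl]-12-nitro-1,15-dioxopentadeca-5,9-dien-2-yl]triphenylphosphonium chloride | [Cl-].[O-][N+](=O)C(C/C(C)=C/CC/C(C)=C/CCC(C(=O)OC)[P+](c1ccccc1)(c1ccccc1)c1ccccc1)[C@@H](/C(C)=C/CC=C(C)C)CC=O
F7 | step 13 | methyl (1E,4E,8E,11RS,12R)-11-amino-5,9-dimethyl-12-[(2E)-6-methylhepta-2,5-dien-2-yl]cyclotetradeca-1(14),4,8-triene-1-carboxylate | COC(=O)/C1=C/C[C@H](/C(C)=C/CC=C(C)C)C(N)C/C(C)=C/CC/C(C)=C/CC1
F8 | step 4 | (3E)-3,7-dimethyl-1-nitroocta-3,6-dien-2-ol (racemic, not isolated) | [O-][N+](=O)CC(O)/C(C)=C/CC=C(C)C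
F9 | step 4 | (1E,3E)-3,7-dimethyl-1-nitroocta-1,3,6-triene | [O-][N+](=O)/C=C/C(C)=C/CC=C(C)C
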